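## Retrosynthetic overview (labdane numbering; ring A = C1–C5, C10; ring B = C5–C10)

1. The 1,2-dioxepane ring is closed last, by addition of the C11 hydroperoxide of dial 29 to the C15 aldehyde; the (E)-enal comes from a Wittig reaction of α-peroxy aldehyde 21 with formyl ylide 27.
2. The C11–OOH group comes from a Schenck ene reaction of singlet oxygen with the (Z)-propenyl group of 17, which is made from 7β-silyloxy-albicanal 16, methyl albicanate 11 and bicyclic β-keto ester 10.
3. Rings A and B are formed in one cascade from the acyclic enyne β-keto ester 8: ring A closes first through the bond C1–C2 (terminal alkene carbon to terminal alkyne carbon), ring B follows through C9–C10.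
4. Enabling feature: C10 is a quaternary carbon shared by rings A and B that carries a methyl group and the unsubstituted ring A methylene C1. Written as a 2-propenyl group (C1=C10) on C5, its terminus C1 can bond to C2 while the tertiary C10 cation is caught by C9; the fully substituted C4 (gem-dimethyl) beside the alkyne has no hydrogen to divert the cascade.
5. Enyne 8 comes from the acetoacetate dianion and iodide 7, which comes from the (R)-alcohol 6 (lipase resolution), made by tert-propargylation of methyl acetoacetate and methylenation.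

Key step: step 7

Assumption (hemiperacetal centre): C15 of the cyclic peroxy hemiacetal equilibrates through the open hydroperoxy aldehyde; the 15R epimer of the target is taken to be the thermodynamically preferred form.
Assumption (resolution): the lipase is taken to acylate the S alcohol faster, so that the R alcohol is recovered unreacted; with the opposite preference the R enantiomer would leave the same step as its acetate and be released with K2CO3/MeOH.

## Route

Step 1
Reactants: 1 methyl acetoacetate; 2 3-chloro-3-methylbut-1-yne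
Product: 3 methyl 2-acetyl-3,3-dimethylpent-4-ynoate (racemic)
Conditions: NaOMe, MeOH, 0 °C to rt
Reagents that add atoms: none
Why: Base-induced loss of chloride from the tertiary propargylic chloride gives the dimethylallenylidene zwitterion–carbene, which a soft stabilised enolate captures at the tertiary carbon (tert-propargylic alkylation), setting the quaternary C4 with its ethynyl group; the new CH centre is labile and of no consequence.

Step 2
Reactants: 3 methyl 2-acetyl-3,3-dimethylpent-4-ynoate
Product: 4 methyl 3,3-dimethyl-2-(prop-1-en-2-yl)pent-4-ynoate (racemic)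
Conditions: Zn, CH2Br2, TiCl4, THF/CH2Cl2, 0 °C to rt
Reagents that add atoms: dibromomethane BrCBr
Why: Takai–Lombardo methylenation is non-basic and so suits an enolisable, hindered β-keto ester ketone while leaving ester and terminal alkyne alone; it turns the acetyl group into the 2-propenyl unit (C10, C1 and the C10 methyl).

Step 3
Reactants: 4 methyl 3,3-dimethyl-2-(prop-1-en-2-yl)pent-4-ynoate
Product: 5 (±)-3,3-dimethyl-2-(prop-1-en-2-yl)pent-4-yn-1-ol
Conditions: LiAlH4, Et2O, 0 °C
Reagents that add atoms: none
Why: Hydride reduction of the ester gives the primary alcohol (C6) without touching the isolated alkene or the remote alkyne.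

Step 4
Reactants: 5 (±)-3,3-dimethyl-2-(prop-1-en-2-yl)pent-4-yn-1-ol
Product: 6 (R)-3,3-dimethyl-2-(prop-1-en-2-yl)pent-4-yn-1-ol
Conditions: Burkholderia cepacia lipase (Amano PS), vinyl acetate, t-BuOMe, rt, stopped a little beyond half conversion
Reagents that add atoms: none
Why: Lipase-catalysed kinetic resolution of a primary alcohol with a β-stereocentre flanked by a medium (2-propenyl) and a large (tert-propargyl) group, as practised for lavandulol-type alcohols, should leave the slow-reacting R alcohol in high enantiomeric purity once conversion passes one half; this fixes C5.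

Step 5
Reactants: 6 (R)-3,3-dimethyl-2-(prop-1-en-2-yl)pent-4-yn-1-ol
Product: 7 (R)-3-(iodomethyl)-2,4,4-trimethylhex-1-en-5-yne
Conditions: I2, PPh3, imidazole, CH2Cl2, 0 °C to rt
Reagents that add atoms: iodine II
Why: Appel-type iodination of the primary alcohol proceeds by SN2 at the CH2 group and leaves the adjacent stereocentre untouched.

Step 6
Reactants: 7 (R)-3-(iodomethyl)-2,4,4-trimethylhex-1-en-5-yne; 1 methyl acetoacetate
Product: 8 methyl (6R)-7,7-dimethyl-3-oxo-6-(prop-1-en-2-yl)non-8-ynoate
Conditions: NaH, THF, 0 °C; n-BuLi, 0 °C; then 7, DMPU, 0 °C to rt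
Reagents that add atoms: none
Why: The acetoacetate dianion is alkylated at its terminal (γ) carbon, which adds C7–C9 and the ester as a β-keto ester; the β-branched primary iodide reacts slowly but cleanly by SN2 with DMPU, and excess dianion absorbs the acetylenic proton.

Step 7
Reactants: 8 methyl (6R)-7,7-dimethyl-3-oxo-6-(prop-1-en-2-yl)non-8-ynoate
Product: 9 methyl (1R,4aS,8aS)-5,5,8a-trimethyl-2-oxo-1,2,3,4,4a,5,8,8a-octahydronaphthalene-1-carboxylate (trans-fused; labdane numbering: Δ2, 8-oxo, 9β-CO2Me)
Conditions: [(2-biphenylyl)(t-Bu)2P]AuCl (5 mol %), AgSbF6 (5 mol %), CH2Cl2, −20 °C to rt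
Reagents that add atoms: none
Why: Proposed new method: the cationic phosphine–gold complex activates only the terminal alkyne, the terminal carbon C1 of the 2-propenyl group attacks C2 anti to gold (ring A, 6-endo-dig at the alkyne and 6-endo-trig at the alkene) to leave an alkenyl-gold at C3 and a tertiary cation at C10, and the enol carbon C9 of the β-keto ester captures that cation (ring B, 6-(enolendo)-exo-trig) before protodeauration releases 9. The closest known reaction types are the gold-catalysed 6-endo-dig cyclisation of 1,5-enynes with intramolecular capture of the cyclohexenyl cation (enyne polycyclisation) and the Lewis-acid polyene cyclisation terminated by a β-keto ester enol; new is their union, with the terminating tether on the homopropargylic carbon C5. The quaternary C10 is set by the existing C5 centre: in the chair–chair array C5–H eclipses the C1=C10 bond, the C4 arm and the C6 arm lie on opposite faces, and anti addition of C2 and C9 across the π bond places the C10 methyl trans to H-5 (trans-decalin). C9 is an epimerisable β-keto ester centre and should settle with the ester equatorial (9α-H). The step needs 6-endo over 5-exo-dig closure and C- over O-capture: the methyl on C10 puts the charge on C10, the fully substituted C4 removes the hydride shift that leads other 1,5-enynes to bicyclo[3.1.0]hexenes and adds a Thorpe–Ingold effect, and an O-alkylated tertiary enol ether can re-ionise and funnel to the C-alkylated product.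

Step 8
Reactants: 9 methyl (1R,4aS,8aS)-5,5,8a-trimethyl-2-oxo-1,2,3,4,4a,5,8,8a-octahydronaphthalene-1-carboxylate
Product: 10 methyl (1R,4aS,8aS)-5,5,8a-trimethyl-2-oxodecahydronaphthalene-1-carboxylate
Conditions: H2 (1 atm), Pd/C, EtOAc, rt
Reagents that add atoms: none
Why: Heterogeneous hydrogenation of the only C=C bond (cis-disubstituted C2=C3, the trace of the alkyne) gives the saturated ring A while ketone, ester and all stereocentres are untouched.

Step 9
Reactants: 10 methyl (1R,4aS,8aS)-5,5,8a-trimethyl-2-oxodecahydronaphthalene-1-carboxylate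
Product: 11 methyl albicanate [methyl (1S,4aS,8aS)-5,5,8a-trimethyl-2-methylidenedecahydronaphthalene-1-carboxylate]
Conditions: Zn, CH2Br2, TiCl4, THF/CH2Cl2, 0 °C to rt
Reagents that add atoms: dibromomethane BrCBr
Why: Takai–Lombardo methylenation converts the hindered, enolisable C8 ketone into the exocyclic 8(17)-methylene under non-basic conditions, so the equatorial C9 ester is neither epimerised nor brought into conjugation.

Step 10
Reactants: 11 methyl albicanate
Product: 12 methyl 7α-hydroxyalbicanate (axial 7-OH)
Conditions: SeO2 (cat.), t-BuOOH, CH2Cl2, rt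
Reagents that add atoms: selenium dioxide O=[Se]=O; tert-butyl hydroperoxide CC(C)(C)OO
Why: The selenium dioxide ene reaction and [2,3]-sigmatropic shift oxidise the CH2 flank (C7) of the 1,1-disubstituted alkene in preference to the tertiary C9–H and deliver oxygen axially from the α face, giving the 7α alcohol that the next two steps invert.

Step 11
Reactants: 12 methyl 7α-hydroxyalbicanate
Product: 13 methyl 7-oxoalbicanate
Conditions: Dess–Martin periodinane, NaHCO3, CH2Cl2, 0 °C
Reagents that add atoms: none
Why: Buffered Dess–Martin oxidation of the allylic alcohol gives the exocyclic enone under near-neutral conditions, which keeps the 8(17) double bond from moving into the ring.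

Step 12
Reactants: 13 methyl 7-oxoalbicanate
Product: 14 methyl 7β-hydroxyalbicanate (equatorial 7-OH)
Conditions: NaBH4, CeCl3·7H2O, MeOH, −78 °C
Reagents that add atoms: none
Why: Luche reduction is 1,2-selective for the α-methylene ketone, and axial hydride delivery on the α face, opposite the angular methyl, should give the equatorial 7β alcohol of the target.

Step 13
Reactants: 14 methyl 7β-hydroxyalbicanate
Product: 15 methyl 7β-(triethylsilyloxy)albicanate
Conditions: Et3SiOTf, 2,6-lutidine, CH2Cl2, −78 °C
Reagents that add atoms: triethylsilyl trifluoromethanesulfonate CC[Si](CC)(CC)OS(=O)(=O)C(F)(F)F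
Why: Silylation protects the allylic alcohol with a group that survives hydride, ylide and oxidant, shields the neighbouring 8(17)-alkene and falls off in the final mild acid step.

Step 14
Reactants: 15 methyl 7β-(triethylsilyloxy)albicanate
Product: 16 7β-(triethylsilyloxy)albicanal [7β-(triethylsilyloxy)drim-8(12)-en-11-al]
Conditions: i-Bu2AlH (1.1 equiv), CH2Cl2, −78 °C; aq. potassium sodium tartrate
Reagents that add atoms: none
Why: The tetrahedral aluminate of this hindered ester beside the quaternary C10 is stable at −78 °C, so partial reduction stops at the aldehyde (C11), which is used at once to avoid epimerisation at C9.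

Step 15
Reactants: 16 7β-(triethylsilyloxy)albicanal
Product: 17 (5S,7S,9R,10S,11Z)-7-(triethylsilyloxy)-14,15,16-trinorlabda-8(17),11-diene (9β-(Z)-prop-1-enyl)
Conditions: EtPPh3Br, KN(SiMe3)2, THF, −78 to 0 °C
Reagents that add atoms: ethyltriphenylphosphonium bromide CC[P+](c1ccccc1)(c1ccccc1)c1ccccc1.[Br-]
Why: The Wittig reaction of a non-stabilised ylide under salt-free, kinetically controlled conditions gives the Z alkene, which the ene reaction requires.

Step 16
Reactants: 17 (5S,7S,9R,10S,11Z)-7-(triethylsilyloxy)-14,15,16-trinorlabda-8(17),11-diene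
Product: 18 (11S)-11-hydroperoxy-7β-(triethylsilyloxy)-14,15,16-trinorlabda-8(17),12-diene
Conditions: O2, tetraphenylporphyrin (cat.), hν (visible), CH2Cl2, −20 °C
Reagents that add atoms: oxygen O=O
Why: In this Schenck ene reaction, A(1,3) strain with the cis methyl holds C9–H in the alkene plane, so only a methyl hydrogen can be abstracted (oxygen to C11, double bond to C12=C13), and singlet oxygen should approach the face anti to the quaternary C10 to give the 11S hydroperoxide; the cis-disubstituted alkene also reacts faster than the shielded 1,1-disubstituted 8(17)-alkene.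

Step 17
Reactants: 18 (11S)-11-hydroperoxy-7β-(triethylsilyloxy)-14,15,16-trinorlabda-8(17),12-diene
Product: 19 (11S)-11-[(2-methoxypropan-2-yl)peroxy]-7β-(triethylsilyloxy)-14,15,16-trinorlabda-8(17),12-diene
Conditions: 2-methoxypropene, pyridinium p-toluenesulfonate (cat.), CH2Cl2, 0 °C
Reagents that add atoms: 2-methoxypropene COC(C)=C
Why: Acid-catalysed addition of the hydroperoxide to the enol ether gives a peroxyketal, a protecting group for OOH that tolerates oxidants and ylides and is removed by dilute acid.

Step 18
Reactants: 19 (11S)-11-[(2-methoxypropan-2-yl)peroxy]-7β-(triethylsilyloxy)-14,15,16-trinorlabda-8(17),12-diene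
Product: 21 (11R)-11-[(2-methoxypropan-2-yl)peroxy]-7β-(triethylsilyloxy)-13,14,15,16-tetranorlabd-8(17)-en-12-al, via 12,13-diol 20 (not isolated)
Conditions: OsO4 (2 mol %), NaIO4, 2,6-lutidine, dioxane/H2O, 0 °C to rt
Reagents that add atoms: osmium tetroxide O=[Os](=O)(=O)=O; sodium periodate [Na+].[O-]I(=O)(=O)=O
Why: Lemieux–Johnson cleavage should take the monosubstituted vinyl group before the 8(17)-methylene, which is 1,1-disubstituted and flanked by the silyl ether and the C9 branch, and lutidine buffering protects the peroxyketal; the peroxide-bearing centre is unchanged (the descriptor changes only by priority).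

Step 19
Reactants: 22 3-bromo-1,1-dimethoxypropane; 23 triphenylphosphine
Product: 24 (3,3-dimethoxypropyl)triphenylphosphonium bromide
Conditions: NaHCO3 (acid scavenger), MeCN, 80 °C
Reagents that add atoms: none
Why: SN2 quaternisation of triphenylphosphine by the primary bromide gives the phosphonium salt, and the solid bicarbonate keeps the acetal intact.

Step 20
Reactants: 24 (3,3-dimethoxypropyl)triphenylphosphonium bromide; 25 ethyl formate
Product: 27 4,4-dimethoxy-2-(triphenyl-λ5-phosphanylidene)butanal, via (3,3-dimethoxypropylidene)triphenylphosphorane 26 (not isolated)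
Conditions: KOt-Bu, THF, 0 °C; HCO2Et, 0 °C to rt
Reagents that add atoms: none
Why: C-formylation of the non-stabilised ylide by the formate ester, followed by loss of a proton, gives the formyl-stabilised ylide that carries C13–C16.

Step 21
Reactants: 21 (11R)-11-[(2-methoxypropan-2-yl)peroxy]-7β-(triethylsilyloxy)-13,14,15,16-tetranorlabd-8(17)-en-12-al; 27 4,4-dimethoxy-2-(triphenyl-λ5-phosphanylidene)butanal
Product: 28 (11S,12E)-15,15-dimethoxy-11-[(2-methoxypropan-2-yl)peroxy]-7β-(triethylsilyloxy)labda-8(17),12-dien-16-al
Conditions: toluene, 60 °C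
Reagents that add atoms: none
Why: The Wittig reaction of the formyl-stabilised, α-substituted ylide is neutral (no Kornblum–DeLaMare cleavage of the peroxyketal-protected α-peroxy aldehyde, a substrate class known to tolerate ylides) and E-selective, so the formyl group ends trans to C11 as in the target.

Step 22
Reactants: 28 (11S,12E)-15,15-dimethoxy-11-[(2-methoxypropan-2-yl)peroxy]-7β-(triethylsilyloxy)labda-8(17),12-dien-16-al
Product: 30 (5S,7S,9R,10S,11S,15R)-7,15-dihydroxy-11,15-epidioxylabda-8(17),12-dien-16-al (CNP0269954.2), via hydroperoxy dial 29 (not isolated)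
Conditions: AcOH/THF/H2O (3:1:1), rt to 30 °C
Reagents that add atoms: water O
Why: Aqueous acetic acid removes the peroxyketal, the triethylsilyl ether and the dimethyl acetal in one operation, and the freed C11 hydroperoxide adds to the C15 aldehyde (the only carbonyl it can reach across the E double bond) to close the seven-membered cyclic peroxy hemiacetal, whose C15 centre equilibrates to the 15R epimer.

## Compound list

1 | methyl acetoacetate | CC(=O)CC(=O)OC | starting material
2 | 3-chloro-3-methylbut-1-yne | C#CC(C)(C)Cl | starting material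
3 | methyl 2-acetyl-3,3-dimethylpent-4-ynoate (racemic) | CC(=O)C(C(=O)OC)C(C)(C)C#C | intermediate
4 | methyl 3,3-dimethyl-2-(prop-1-en-2-yl)pent-4-ynoate (racemic) | C=C(C)C(C(=O)OC)C(C)(C)C#C | intermediate
5 | (±)-3,3-dimethyl-2-(prop-1-en-2-yl)pent-4-yn-1-ol | C=C(C)C(CO)C(C)(C)C#C | intermediate
6 | (R)-3,3-dimethyl-2-(prop-1-en-2-yl)pent-4-yn-1-ol | C#CC(C)(C)[C@@H](C(C)=C)CO | intermediate
7 | (R)-3-(iodomethyl)-2,4,4-trimethylhex-1-en-5-yne | C#CC(C)(C)[C@@H](C(C)=C)CI | intermediate
8 | methyl (6R)-7,7-dimethyl-3-oxo-6-(prop-1-en-2-yl)non-8-ynoate | C#CC(C)(C)[C@@H](C(C)=C)CCC(=O)CC(=O)OC | intermediate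
9 | methyl (1R,4aS,8aS)-5,5,8a-trimethyl-2-oxo-1,2,3,4,4a,5,8,8a-octahydronaphthalene-1-carboxylate | O=C1[C@H](C(=O)OC)[C@@]2(C)CC=CC(C)(C)[C@@H]2CC1 | intermediate
10 | methyl (1R,4aS,8aS)-5,5,8a-trimethyl-2-oxodecahydronaphthalene-1-carboxylate | O=C1[C@H](C(=O)OC)[C@@]2(C)CCCC(C)(C)[C@@H]2CC1 | intermediate
11 | methyl albicanate [methyl (1S,4aS,8aS)-5,5,8a-trimethyl-2-methylidenedecahydronaphthalene-1-carboxylate] | C=C1[C@H](C(=O)OC)[C@@]2(C)CCCC(C)(C)[C@@H]2CC1 | intermediate
12 | methyl 7α-hydroxyalbicanate | C=C1[C@H](C(=O)OC)[C@@]2(C)CCCC(C)(C)[C@@H]2C[C@H]1O | intermediate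
13 | methyl 7-oxoalbicanate | C=C1[C@H](C(=O)OC)[C@@]2(C)CCCC(C)(C)[C@@H]2CC1=O | intermediate
14 | methyl 7β-hydroxyalbicanate | C=C1[C@H](C(=O)OC)[C@@]2(C)CCCC(C)(C)[C@@H]2C[C@@H]1O | intermediate
15 | methyl 7β-(triethylsilyloxy)albicanate | C=C1[C@H](C(=O)OC)[C@@]2(C)CCCC(C)(C)[C@@H]2C[C@@H]1O[Si](CC)(CC)CC | intermediate
16 | 7β-(triethylsilyloxy)albicanal | C=C1[C@H](C=O)[C@@]2(C)CCCC(C)(C)[C@@H]2C[C@@H]1O[Si](CC)(CC)CC | intermediate
17 | (5S,7S,9R,10S,11Z)-7-(triethylsilyloxy)-14,15,16-trinorlabda-8(17),11-diene | C=C1[C@H](/C=C\C)[C@@]2(C)CCCC(C)(C)[C@@H]2C[C@@H]1O[Si](CC)(CC)CC | intermediate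
18 | (11S)-11-hydroperoxy-7β-(triethylsilyloxy)-14,15,16-trinorlabda-8(17),12-diene | C=C1[C@H]([C@@H](OO)C=C)[C@@]2(C)CCCC(C)(C)[C@@H]2C[C@@H]1O[Si](CC)(CC)CC | intermediate
19 | (11S)-11-[(2-methoxypropan-2-yl)peroxy]-7β-(triethylsilyloxy)-14,15,16-trinorlabda-8(17),12-diene | C=C1[C@H]([C@@H](OOC(C)(C)OC)C=C)[C@@]2(C)CCCC(C)(C)[C@@H]2C[C@@H]1O[Si](CC)(CC)CC | intermediate
20 | 12,13-diol from 19 (C12 epimers; not isolated) | C=C1[C@H]([C@@H](OOC(C)(C)OC)C(O)CO)[C@@]2(C)CCCC(C)(C)[C@@H]2C[C@@H]1O[Si](CC)(CC)CC | intermediate
21 | (11R)-11-[(2-methoxypropan-2-yl)peroxy]-7β-(triethylsilyloxy)-13,14,15,16-tetranorlabd-8(17)-en-12-al | C=C1[C@H]([C@@H](OOC(C)(C)OC)C=O)[C@@]2(C)CCCC(C)(C)[C@@H]2C[C@@H]1O[Si](CC)(CC)CC | intermediate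
22 | 3-bromo-1,1-dimethoxypropane | COC(CCBr)OC | starting material
23 | triphenylphosphine | c1ccc(cc1)P(c1ccccc1)c1ccccc1 | starting material
24 | (3,3-dimethoxypropyl)triphenylphosphonium bromide | COC(CC[P+](c1ccccc1)(c1ccccc1)c1ccccc1)OC.[Br-] | intermediate
25 | ethyl formate | CCOC=O | starting material
26 | (3,3-dimethoxypropylidene)triphenylphosphorane (not isolated) | COC(CC=P(c1ccccc1)(c1ccccc1)c1ccccc1)OC | intermediate
27 | 4,4-dimethoxy-2-(triphenyl-λ5-phosphanylidene)butanal | COC(CC(C=O)=P(c1ccccc1)(c1ccccc1)c1ccccc1)OC | intermediate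
28 | (11S,12E)-15,15-dimethoxy-11-[(2-methoxypropan-2-yl)peroxy]-7β-(triethylsilyloxy)labda-8(17),12-dien-16-al | C=C1[C@H]([C@@H](OOC(C)(C)OC)/C=C(/C=O)CC(OC)OC)[C@@]2(C)CCCC(C)(C)[C@@H]2C[C@@H]1O[Si](CC)(CC)CC | intermediate
29 | (11S,12E)-11-hydroperoxy-7β-hydroxylabda-8(17),12-diene-15,16-dial (not isolated) | C=C1[C@H]([C@@H](OO)/C=C(/C=O)CC=O)[C@@]2(C)CCCC(C)(C)[C@@H]2C[C@@H]1O | intermediate
30 | (5S,7S,9R,10S,11S,15R)-7,15-dihydroxy-11,15-epidioxylabda-8(17),12-dien-16-al (CNP0269954.2) | C=C1[C@H]([C@@H]2C=C(C=O)C[C@H](O)OO2)[C@@]2(C)CCCC(C)(C)[C@@H]2C[C@@H]1O | target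

## Step count and risks

Total step count: 22. Longest linear sequence: 20 steps (steps 1–18, 21 and 22); steps 19 and 20 make the ylide branch.

Step 7 (Proposed new method). The cascade may stall after the first ring closure: capture of the C10 cation by C9 can lose to O-alkylation of the enol, to hydration of the alkyne, or to fragmentation of the C4–C5 bond of the cyclohexenyl cation (an acetylenic Cope-type ring opening). The fallback uses known chemistry, sets out from 8 and comes back at 9, and separates the two ring closures. Gold-catalysed 6-endo-dig methoxycyclisation of the 1,5-enyne ([(2-biphenylyl)(t-Bu)2P]AuCl/AgSbF6, CH2Cl2/MeOH) still closes ring A through C1–C2 and stores the C10 cation as the tertiary methyl ether methyl 5-[(1S)-6-methoxy-2,2,6-trimethylcyclohex-3-en-1-yl]-3-oxopentanoate F1. SnCl4 in CH2Cl2 at −78 °C then ionises the ether, and the β-keto ester enol closes ring B as in the classical Lewis-acid, β-keto-ester-terminated cation–olefin cyclisation, to give 9.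

Step 16. Poor π-facial discrimination at C11, or a competing ene reaction at the 8(17)-methylene, would erode the C11 configuration. The fallback sets out from 16 and comes back at 19; it sets C11 by reagent control and SN2 inversion instead of by the ene reaction. Vinylmagnesium bromide adds to 16 to give the epimeric alcohols (11RS)-7β-(triethylsilyloxy)-14,15,16-trinorlabda-8(17),12-dien-11-ol F2, and Dess–Martin oxidation gives 7β-(triethylsilyloxy)-14,15,16-trinorlabda-8(17),12-dien-11-one F3. Reduction with BH3·SMe2 and the (S)-CBS oxazaborolidine gives (11R)-7β-(triethylsilyloxy)-14,15,16-trinorlabda-8(17),12-dien-11-ol F4. Triflation (Tf2O, 2,6-lutidine, −78 °C) gives (11R)-7β-(triethylsilyloxy)-14,15,16-trinorlabda-8(17),12-dien-11-yl trifluoromethanesulfonate F5, which is displaced with inversion by 2-methoxyprop-2-yl hydroperoxide and CsOH in DMF to give 19.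

Step 18. Osmylation may not discriminate enough, and the 8(17)-methylene may be oxidised alongside the vinyl group. The fallback sets out from 19 and comes back at 28, so that no oxidative cleavage is needed. Cross-metathesis of 19 with 4,4-dimethoxy-2-methylidenebutanal F6 (from 4,4-dimethoxybutanal by α-methylenation with aqueous formaldehyde and pyrrolidinium propionate), with the second-generation Hoveyda–Grubbs catalyst RuCl2(H2IMes)(=CH-C6H4-2-O-i-Pr) in CH2Cl2 at 40 °C, should give the E enal 28 directly. The hindered 1,1-disubstituted ring alkene does not take part, dialkyl peroxides tolerate the catalyst, and steps 19 to 21 fall away.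

Further compounds
F1 | step 7 | methyl 5-[(1S)-6-methoxy-2,2,6-trimethylcyclohex-3-en-1-yl]-3-oxopentanoate (C6 epimers) | COC1(C)CC=CC(C)(C)[C@@H]1CCC(=O)CC(=O)OC
F2 | step 16 | (11RS)-7β-(triethylsilyloxy)-14,15,16-trinorlabda-8(17),12-dien-11-ol | C=C1[C@H](C(O)C=C)[C@@]2(C)CCCC(C)(C)[C@@H]2C[C@@H]1O[Si](CC)(CC)CC
F3 | step 16 | 7β-(triethylsilyloxy)-14,15,16-trinorlabda-8(17),12-dien-11-one | C=C1[C@H](C(=O)C=C)[C@@]2(C)CCCC(C)(C)[C@@H]2C[C@@H]1O[Si](CC)(CC)CC
F4 | step 16 | (11R)-7β-(triethylsilyloxy)-14,15,16-trinorlabda-8(17),12-dien-11-ol | C=C1[C@H]([C@H](O)C=C)[C@@]2(C)CCCC(C)(C)[C@@H]2C[C@@H]1O[Si](CC)(CC)CC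
F5 | step 16 | (11R)-7β-(triethylsilyloxy)-14,15,16-trinorlabda-8(17),12-dien-11-yl trifluoromethanesulfonate | C=C1[C@H]([C@H](OS(=O)(=O)C(F)(F)F)C=C)[C@@]2(C)CCCC(C)(C)[C@@H]2C[C@@H]1O[Si](CC)(CC)CC
F6 | step 18 | 4,4-dimethoxy-2-methylidenebutanal | C=C(C=O)CC(OC)OC
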